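The target is reached by taking both hydroxyl groups off in the retrosynthetic direction. That leads to the achiral C40 hydrocarbon 7,8-didehydro-7',8'-dihydro-β,β-carotene, assembled from two C15 phosphonium salts and the C10 trienedial by two Wittig reactions. A carotene β-ring 3-hydroxylase (CrtZ type) then oxidises the homoallylic CH2 groups C3 of ring A (the alkyne-bearing ring) and C3' of ring B (the CH2CH2-linked ring) in one operation. This makes both C–O bonds and both stereocentres (3R,3'R) without touching the polyene or closing a ring. The step exploits the fact that both 2,6,6-trimethylcyclohexene end rings are identical to the β-ring of β-carotene, which the enzyme recognises.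

Key step: step 9

Remark: 2,2,6-trimethylcyclohexanone is used as the racemate because its only stereocentre is lost in step 1; the hydroxylase is a CrtZ-type enzyme, not specified in advance, used as a membrane fraction of recombinant Escherichia coli.

Step 1
Reactants: 1 2,2,6-trimethylcyclohexanone
Product: 3 2,6,6-trimethylcyclohex-1-en-1-yl trifluoromethanesulfonate, via lithium enolate 2 (not isolated)
Conditions: LiN(i-Pr)2 (1.1 equiv), THF, −78 → 0 °C; PhNTf2 (1.1 equiv), −78 °C → rt
Reagents that add atoms: N-phenylbis(trifluoromethanesulfonimide) (PhNTf2), O=S(=O)(N(c1ccccc1)S(=O)(=O)C(F)(F)F)C(F)(F)F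
Why: The ketone has a single α-hydrogen, so deprotonation can give only one enolate, which is O-sulfonylated by PhNTf2 (enol triflate formation).

Step 2
Reactants: 3 2,6,6-trimethylcyclohex-1-en-1-yl trifluoromethanesulfonate; 4 (E)-3-methylpent-2-en-4-yn-1-ol (1.3 equiv)
Product: 5 (E)-3-methyl-5-(2,6,6-trimethylcyclohex-1-en-1-yl)pent-2-en-4-yn-1-ol
Conditions: Pd(PPh3)4 (5 mol %), CuI (10 mol %), i-Pr2NH, DMF, 50 °C, argon
Reagents that add atoms: none
Why: Sonogashira coupling of a vinyl triflate with a terminal alkyne (zerovalent palladium, CuI co-catalyst) tolerates the free allylic alcohol and carries the E double bond of 4 unchanged into the enyne.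

Step 3
Reactants: 5 (E)-3-methyl-5-(2,6,6-trimethylcyclohex-1-en-1-yl)pent-2-en-4-yn-1-ol
Product: 7 [(E)-3-methyl-5-(2,6,6-trimethylcyclohex-1-en-1-yl)pent-2-en-4-yn-1-yl]triphenylphosphonium bromide (C15 salt of ring A), via allylic bromide 6 (not isolated)
Conditions: PBr3 (0.4 equiv), pyridine (cat.), Et2O, −10 → 0 °C; aq NaHCO3 wash; PPh3 (1.1 equiv), EtOAc, rt, dark
Reagents that add atoms: phosphorus tribromide, BrP(Br)Br; triphenylphosphine, c1ccc(cc1)P(c1ccccc1)c1ccccc1
Why: PBr3 turns the primary allylic alcohol into the bromide by SN2 displacement at low temperature without ionisation, so the 9E bond beside the alkyne is kept, and PPh3 then displaces bromide (phosphine quaternisation) to give a crystallisable Wittig salt.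

Step 4
Reactants: 8 dihydro-β-ionone, 4-(2,6,6-trimethylcyclohex-1-en-1-yl)butan-2-one
Product: 9 ethyl (E)-3-methyl-5-(2,6,6-trimethylcyclohex-1-en-1-yl)pent-2-enoate
Conditions: (EtO)2P(O)CH2CO2Et (1.5 equiv), NaH (1.5 equiv), THF, 0 °C → reflux; chromatography to remove the minor Z ester
Reagents that add atoms: triethyl phosphonoacetate, CCOC(=O)CP(=O)(OCC)OCC
Why: Horner–Wadsworth–Emmons olefination of the methyl ketone should place the ester trans to the larger CH2CH2 chain in the main isomer, and the geometry is fixed here by separating the esters.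

Step 5
Reactants: 9 ethyl (E)-3-methyl-5-(2,6,6-trimethylcyclohex-1-en-1-yl)pent-2-enoate
Product: 10 (E)-3-methyl-5-(2,6,6-trimethylcyclohex-1-en-1-yl)pent-2-en-1-ol
Conditions: i-Bu2AlH (2.2 equiv), CH2Cl2, −78 → 0 °C; aq KNaC4H4O6
Reagents that add atoms: none
Why: i-Bu2AlH reduces the conjugated ester to the allylic alcohol by 1,2-hydride delivery (ester reduction) and leaves both C=C bonds untouched.

Step 6
Reactants: 10 (E)-3-methyl-5-(2,6,6-trimethylcyclohex-1-en-1-yl)pent-2-en-1-ol
Product: 12 [(E)-3-methyl-5-(2,6,6-trimethylcyclohex-1-en-1-yl)pent-2-en-1-yl]triphenylphosphonium bromide (C15 salt of ring B), via allylic bromide 11 (not isolated)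
Conditions: PBr3 (0.4 equiv), pyridine (cat.), Et2O, −10 → 0 °C; aq NaHCO3 wash; PPh3 (1.1 equiv), EtOAc, rt, dark
Reagents that add atoms: phosphorus tribromide, BrP(Br)Br; triphenylphosphine, c1ccc(cc1)P(c1ccccc1)c1ccccc1
Why: As in step 3, SN2 bromination of the primary allylic alcohol followed by phosphine quaternisation keeps the trisubstituted E double bond and avoids cation-olefin side reactions.

Step 7
Reactants: 7 C15 salt of ring A; 13 (2E,4E,6E)-2,7-dimethylocta-2,4,6-trienedial (2.5 equiv)
Product: 15 (2E,4E,6E,8E,10E)-2,7,11-trimethyl-13-(2,6,6-trimethylcyclohex-1-en-1-yl)trideca-2,4,6,8,10-pentaen-12-ynal (7,8-didehydro-12'-apo-β-caroten-12'-al), via acetylenic ylide 14 (not isolated)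
Conditions: NaOMe (1.1 equiv, in MeOH) added dropwise, CH2Cl2, −10 °C → rt; then heptane, 80 °C, dark, argon; chromatography (excess 13 recovered)
Reagents that add atoms: none
Why: Wittig olefination forms C11=C12, mono-condensation is favoured because the dialdehyde is in excess and more electrophilic than the vinylogous C25 aldehyde formed, and the hindered 11Z isomer should revert thermally to 11E without iodine or light, which would disturb the 9E bond.

Step 8
Reactants: 15 7,8-didehydro-12'-apo-β-caroten-12'-al; 12 C15 salt of ring B (1.3 equiv)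
Product: 17 all-E-7,8-didehydro-7',8'-dihydro-β,β-carotene, via dihydro ylide 16 (not isolated)
Conditions: 12, NaN(SiMe3)2 (1.25 equiv), THF, −78 °C; then 15, −78 °C → rt; then heptane, reflux, dark, argon; crystallisation
Reagents that add atoms: none
Why: The second Wittig olefination forms C11'=C12' by adding the more nucleophilic allylic ylide to the less reactive polyenal, and thermal equilibration of the hindered 11'Z isomer followed by crystallisation should give the all-E hydrocarbon.

Step 9
Reactants: 17 all-E-7,8-didehydro-7',8'-dihydro-β,β-carotene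
Product: 20 (3R,3'R)-7,8-didehydro-7',8'-dihydro-β,β-carotene-3,3'-diol (target), via ring A monool 18 (not isolated), via ring B monool 19 (not isolated)
Conditions: CrtZ-type β-carotene 3,3'-hydroxylase (the member of a screening panel that gives the 3R,3'R diol; membrane fraction, recombinant Escherichia coli), spinach ferredoxin, ferredoxin–NADP+ reductase, NADPH (excess), O2 (air), FeSO4 (trace), catalase, 17 in phosphatidylcholine liposomes, Tris-HCl pH 8.0, 30 °C, dark; extraction, chromatography, crystallisation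
Reagents that add atoms: dioxygen, O=O
Why: Proposed new method: the membrane-bound diiron centre of the CrtZ-type enzyme, reduced by NADPH through ferredoxin–NADP+ reductase and ferredoxin, activates O2 to a high-valent diiron-oxo species that takes one hydrogen atom from C3 of a bound 2,6,6-trimethylcyclohexene ring and gives back OH by radical rebound with retention, once at each end by way of monools 18 and 19; the closest known reaction type is the conversion of β-carotene through β-cryptoxanthin into (3R,3'R)-zeaxanthin by the same enzyme class, and only the alkyne-bearing ring A end is untested. No ring is closed and no skeletal bond is made, so no mode of closure applies; only the C3–O and C3'–O bonds form. Both new stereocentres, C3 of ring A and C3' of ring B, are set R by the active site of the chosen enzyme, which has to present the pro-R hydrogen of each homoallylic CH2 to the oxidant, since the achiral substrate has no bias of its own. The step needs site selectivity for C3 over the allylic C4 and methyl positions, the polyene and the alkyne, and this rests on both end rings being constitutionally the β-ring that the enzyme recognises, while the alkyne at C7–C8 and the saturated C7'–C8' link sit in the chain. Supplying the lipophilic hydrocarbon in liposomes is meant to give the membrane enzyme access to it.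

Compound list
1 | 2,2,6-trimethylcyclohexanone (racemic) | CC1CCCC(C)(C)C1=O | starting material
2 | lithium 2,6,6-trimethylcyclohex-1-en-1-olate | CC1=C(O[Li])C(C)(C)CCC1 | intermediate
3 | 2,6,6-trimethylcyclohex-1-en-1-yl trifluoromethanesulfonate | CC1=C(OS(=O)(=O)C(F)(F)F)C(C)(C)CCC1 | intermediate
4 | (E)-3-methylpent-2-en-4-yn-1-ol | C#C/C(C)=C/CO | starting material
5 | (E)-3-methyl-5-(2,6,6-trimethylcyclohex-1-en-1-yl)pent-2-en-4-yn-1-ol | CC1=C(C#C/C(C)=C/CO)C(C)(C)CCC1 | intermediate
6 | 2-[(E)-5-bromo-3-methylpent-3-en-1-yn-1-yl]-1,3,3-trimethylcyclohex-1-ene | CC1=C(C#C/C(C)=C/CBr)C(C)(C)CCC1 | intermediate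
7 | [(E)-3-methyl-5-(2,6,6-trimethylcyclohex-1-en-1-yl)pent-2-en-4-yn-1-yl]triphenylphosphonium bromide | CC1=C(C#C/C(C)=C/C[P+](c2ccccc2)(c2ccccc2)c2ccccc2)C(C)(C)CCC1.[Br-] | intermediate
8 | dihydro-β-ionone, 4-(2,6,6-trimethylcyclohex-1-en-1-yl)butan-2-one | CC(=O)CCC1=C(C)CCCC1(C)C | starting material
9 | ethyl (E)-3-methyl-5-(2,6,6-trimethylcyclohex-1-en-1-yl)pent-2-enoate | CCOC(=O)/C=C(\C)CCC1=C(C)CCCC1(C)C | intermediate
10 | (E)-3-methyl-5-(2,6,6-trimethylcyclohex-1-en-1-yl)pent-2-en-1-ol | OC/C=C(\C)CCC1=C(C)CCCC1(C)C | intermediate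
11 | 2-[(E)-5-bromo-3-methylpent-3-en-1-yl]-1,3,3-trimethylcyclohex-1-ene | BrC/C=C(\C)CCC1=C(C)CCCC1(C)C | intermediate
12 | [(E)-3-methyl-5-(2,6,6-trimethylcyclohex-1-en-1-yl)pent-2-en-1-yl]triphenylphosphonium bromide | CC1=C(CC/C(C)=C/C[P+](c2ccccc2)(c2ccccc2)c2ccccc2)C(C)(C)CCC1.[Br-] | intermediate
13 | (2E,4E,6E)-2,7-dimethylocta-2,4,6-trienedial | O=C/C(C)=C/C=C/C=C(C)/C=O | starting material
14 | [(E)-3-methyl-5-(2,6,6-trimethylcyclohex-1-en-1-yl)pent-2-en-4-yn-1-ylidene]triphenylphosphorane | CC1=C(C#C/C(C)=C/C=P(c2ccccc2)(c2ccccc2)c2ccccc2)C(C)(C)CCC1 | intermediate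
15 | (2E,4E,6E,8E,10E)-2,7,11-trimethyl-13-(2,6,6-trimethylcyclohex-1-en-1-yl)trideca-2,4,6,8,10-pentaen-12-ynal | CC1=C(C#C/C(C)=C/C=C/C(C)=C/C=C/C=C(C)/C=O)C(C)(C)CCC1 | intermediate
16 | [(E)-3-methyl-5-(2,6,6-trimethylcyclohex-1-en-1-yl)pent-2-en-1-ylidene]triphenylphosphorane | CC1=C(CC/C(C)=C/C=P(c2ccccc2)(c2ccccc2)c2ccccc2)C(C)(C)CCC1 | intermediate
17 | all-E-7,8-didehydro-7',8'-dihydro-β,β-carotene | CC1=C(C#C/C(C)=C/C=C/C(C)=C/C=C/C=C(C)/C=C/C=C(\C)CCC2=C(C)CCCC2(C)C)C(C)(C)CCC1 | intermediate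
18 | (3R)-7,8-didehydro-7',8'-dihydro-β,β-caroten-3-ol (hydroxyl on ring A) | CC1=C(C#C/C(C)=C/C=C/C(C)=C/C=C/C=C(C)/C=C/C=C(\C)CCC2=C(C)CCCC2(C)C)C(C)(C)C[C@H](O)C1 | intermediate
19 | (3'R)-7,8-didehydro-7',8'-dihydro-β,β-caroten-3'-ol (hydroxyl on ring B) | CC1=C(C#C/C(C)=C/C=C/C(C)=C/C=C/C=C(C)/C=C/C=C(\C)CCC2=C(C)C[C@@H](O)CC2(C)C)C(C)(C)CCC1 | intermediate
20 | (3R,3'R)-7,8-didehydro-7',8'-dihydro-β,β-carotene-3,3'-diol | CC1=C(C#C/C(C)=C/C=C/C(C)=C/C=C/C=C(C)/C=C/C=C(\C)CCC2=C(C)C[C@@H](O)CC2(C)C)C(C)(C)C[C@H](O)C1 | target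

Total step count: 9
Longest linear sequence: 6 steps (steps 1, 2, 3, 7, 8, 9)

Steps most likely to fail

Step 9. The enzyme may fail to bind or turn over the substrate at the alkyne-bearing end, hydroxylation may stall after one ring, or transfer of the hydrocarbon from the liposomes to the membrane enzyme may be too slow. The fallback uses known chemistry and takes both hydroxyls from the chiral pool; it sets out from enynol 4 and dialdehyde 13 and comes back at target 20.
- Commercial (4R,6R)-4-hydroxy-2,2,6-trimethylcyclohexanone F1 would be silylated (TBSCl, imidazole, DMF) to TBS ether F2 and converted (LiN(i-Pr)2, then PhNTf2) into the (R)-silyloxy enol triflate F3.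
- Sonogashira coupling of F3 with 4 under the conditions of step 2 should give the silylated C15 enynol F4. This is carried through allylic bromide F5 (PBr3) to phosphonium bromide F6 (PPh3) and condensed with excess 13 as in step 7 to the silylated C25 aldehyde F7.
- For ring B, Heck coupling of F3 with but-3-en-2-one (Pd(OAc)2, PPh3, Et3N, DMF, 70 °C) should give the silyloxy-β-ionone F8. Conjugate reduction with [(Ph3P)CuH]6 in wet benzene should give the 7,8-dihydro ketone F9.
- The chemistry of steps 4 to 6 then leads through (E)-ester F10, allylic alcohol F11 and allylic bromide F12 to phosphonium bromide F13.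
- Wittig reaction of the ylide of F13 with F7 as in step 8 gives the bis-silyl ether F14, and Bu4NF in THF releases 20.
- Both carbinol centres are then inherited from C4 of F1 and are never touched, at the cost of a longer, protected sequence.

Step 7. Olefination may occur at both aldehyde ends, and the 9E bond beside the alkyne may drift towards Z while the ylide is exposed to base and the product to heat. The fallback sets out from allylic bromide 6 and comes back at aldehyde 15. Arbuzov reaction of 6 with triethyl phosphite (neat, 100 °C) gives the diethyl phosphonate F15. Its anion (NaN(SiMe3)2, THF, −78 °C) is condensed with excess 13 in a Horner–Wadsworth–Emmons reaction, which should give E at C11=C12 directly, so that no thermal equilibration is needed.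

Step 2. Oxidative addition to the hindered tetrasubstituted triflate may be slow, so that the alkyne is used up by copper-mediated oxidative dimerisation. The fallback sets out from ketone 1 and enynol 4 and comes back at enynol 5.
- The dilithio derivative of 4 (n-BuLi, 2 equiv, THF, −78 °C) is added to the carbonyl group of 1 to give the propargylic diol F16.
- Ac2O in pyridine acylates only the primary hydroxyl and gives the monoacetate F17.
- Dehydration with POCl3 in pyridine at 90 °C can go only towards the methyl-bearing ring carbon, the other neighbour being quaternary, and gives the enyne acetate F18.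
- K2CO3 in MeOH then returns 5.

Further compounds
F1 | step 9 | (4R,6R)-4-hydroxy-2,2,6-trimethylcyclohexanone | C[C@@H]1C[C@@H](O)CC(C)(C)C1=O
F2 | step 9 | (4R,6R)-4-(tert-butyldimethylsilyloxy)-2,2,6-trimethylcyclohexanone | C[C@@H]1C[C@@H](O[Si](C)(C)C(C)(C)C)CC(C)(C)C1=O
F3 | step 9 | (R)-4-(tert-butyldimethylsilyloxy)-2,6,6-trimethylcyclohex-1-en-1-yl trifluoromethanesulfonate | CC1=C(OS(=O)(=O)C(F)(F)F)C(C)(C)C[C@H](O[Si](C)(C)C(C)(C)C)C1
F4 | step 9 | (E)-5-[(4R)-4-(tert-butyldimethylsilyloxy)-2,6,6-trimethylcyclohex-1-en-1-yl]-3-methylpent-2-en-4-yn-1-ol | CC1=C(C#C/C(C)=C/CO)C(C)(C)C[C@H](O[Si](C)(C)C(C)(C)C)C1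
F5 | step 9 | tert-butyl{[(1R)-4-[(E)-5-bromo-3-methylpent-3-en-1-yn-1-yl]-3,5,5-trimethylcyclohex-3-en-1-yl]oxy}dimethylsilane | CC1=C(C#C/C(C)=C/CBr)C(C)(C)C[C@H](O[Si](C)(C)C(C)(C)C)C1
F6 | step 9 | {(E)-5-[(4R)-4-(tert-butyldimethylsilyloxy)-2,6,6-trimethylcyclohex-1-en-1-yl]-3-methylpent-2-en-4-yn-1-yl}triphenylphosphonium bromide | CC1=C(C#C/C(C)=C/C[P+](c2ccccc2)(c2ccccc2)c2ccccc2)C(C)(C)C[C@H](O[Si](C)(C)C(C)(C)C)C1.[Br-]
F7 | step 9 | (3R)-3-(tert-butyldimethylsilyloxy)-7,8-didehydro-12'-apo-β-caroten-12'-al, all-E | CC1=C(C#C/C(C)=C/C=C/C(C)=C/C=C/C=C(C)/C=O)C(C)(C)C[C@H](O[Si](C)(C)C(C)(C)C)C1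
F8 | step 9 | (E)-4-[(4R)-4-(tert-butyldimethylsilyloxy)-2,6,6-trimethylcyclohex-1-en-1-yl]but-3-en-2-one | CC(=O)/C=C/C1=C(C)C[C@@H](O[Si](C)(C)C(C)(C)C)CC1(C)C
F9 | step 9 | 4-[(4R)-4-(tert-butyldimethylsilyloxy)-2,6,6-trimethylcyclohex-1-en-1-yl]butan-2-one | CC(=O)CCC1=C(C)C[C@@H](O[Si](C)(C)C(C)(C)C)CC1(C)C
F10 | step 9 | ethyl (E)-5-[(4R)-4-(tert-butyldimethylsilyloxy)-2,6,6-trimethylcyclohex-1-en-1-yl]-3-methylpent-2-enoate | CCOC(=O)/C=C(\C)CCC1=C(C)C[C@@H](O[Si](C)(C)C(C)(C)C)CC1(C)C
F11 | step 9 | (E)-5-[(4R)-4-(tert-butyldimethylsilyloxy)-2,6,6-trimethylcyclohex-1-en-1-yl]-3-methylpent-2-en-1-ol | OC/C=C(\C)CCC1=C(C)C[C@@H](O[Si](C)(C)C(C)(C)C)CC1(C)C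
F12 | step 9 | tert-butyl{[(1R)-4-[(E)-5-bromo-3-methylpent-3-en-1-yl]-3,5,5-trimethylcyclohex-3-en-1-yl]oxy}dimethylsilane | BrC/C=C(\C)CCC1=C(C)C[C@@H](O[Si](C)(C)C(C)(C)C)CC1(C)C
F13 | step 9 | {(E)-5-[(4R)-4-(tert-butyldimethylsilyloxy)-2,6,6-trimethylcyclohex-1-en-1-yl]-3-methylpent-2-en-1-yl}triphenylphosphonium bromide | [Br-].c1ccc(cc1)[P+](c1ccccc1)(c1ccccc1)C/C=C(\C)CCC1=C(C)C[C@@H](O[Si](C)(C)C(C)(C)C)CC1(C)C
F14 | step 9 | (3R,3'R)-3,3'-bis(tert-butyldimethylsilyloxy)-7,8-didehydro-7',8'-dihydro-β,β-carotene, all-E | CC1=C(C#C/C(C)=C/C=C/C(C)=C/C=C/C=C(C)/C=C/C=C(\C)CCC2=C(C)C[C@@H](O[Si](C)(C)C(C)(C)C)CC2(C)C)C(C)(C)C[C@H](O[Si](C)(C)C(C)(C)C)C1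
F15 | step 7 | diethyl [(E)-3-methyl-5-(2,6,6-trimethylcyclohex-1-en-1-yl)pent-2-en-4-yn-1-yl]phosphonate | CC1=C(C#C/C(C)=C/CP(=O)(OCC)OCC)C(C)(C)CCC1
F16 | step 2 | 1-[(E)-5-hydroxy-3-methylpent-3-en-1-yn-1-yl]-2,2,6-trimethylcyclohexan-1-ol (racemic mixture of diastereomers) | CC1CCCC(C)(C)C1(O)C#C/C(C)=C/CO
F17 | step 2 | (E)-5-(1-hydroxy-2,2,6-trimethylcyclohexyl)-3-methylpent-2-en-4-yn-1-yl acetate (racemic mixture of diastereomers) | CC1CCCC(C)(C)C1(O)C#C/C(C)=C/COC(C)=O
F18 | step 2 | (E)-3-methyl-5-(2,6,6-trimethylcyclohex-1-en-1-yl)pent-2-en-4-yn-1-yl acetate | CC1=C(C#C/C(C)=C/COC(C)=O)C(C)(C)CCC1
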